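**Retrosynthetic overview**
- Pyranone and oxepine are closed last, in one flask: the polyanion of 3,5-diprenyl-phloroacetophenone is joined to a chiral iodo ester of 2,4-dihydroxybenzoic acid by Claisen acylation (C2–C3), 7-exo C-alkylation (C3–CH2, oxepine) and acid cyclodehydration (O1–C2, pyranone).
- The iodo ester comes from a primary alcohol, obtained by methanolysis of a 1,4-benzodioxepin-5-one lactone.
- The lactone's aryl–O–CH bond (R) comes from an ester-tethered 7-exo opening of an (S)-epoxide by the ortho-phenoxide, with inversion; the epoxy ester comes from 2,4-dihydroxybenzoic acid and (S)-3,3-dimethylglycidyl tosylate (Sharpless epoxidation of prenol).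
- A ring: both prenyl groups are put on phloroacetophenone first, so no alkene has to be oxidised selectively once they are present.
- Ring order: temporary benzodioxepinone (step 3, reopened in the same step), then oxepine, then pyranone (both in step 5).

Assumption: the one stereocenter in the SMILES is (R) (CIP order O-aryl > C(CH3)2OH > CH2 > H); the route makes this enantiomer.

**Step 1**
Reactants: 1 2,4,6-trihydroxyacetophenone; 2 prenyl bromide (1-bromo-3-methylbut-2-ene, 2.2 equiv)
Product: 3 1-[2,4,6-trihydroxy-3,5-bis(3-methylbut-2-en-1-yl)phenyl]ethan-1-one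
Conditions: 10% aq KOH, 0 °C → rt
Reagents that add atoms: none
Why: Base-mediated C-prenylation of an acylphloroglucinol: the phenoxide of 1 reacts as a soft, enolate-like carbon nucleophile with the allylic bromide at both free ring positions (water favours C- over O-alkylation), the known 3,5-diprenyl ketone 3 is separated from mono- and over-alkylated material, and no stereocenter is formed.

**Step 2**
Reactants: 4 prenol (3-methylbut-2-en-1-ol)
Product: 6 [(2S)-3,3-dimethyloxiran-2-yl]methyl 4-methylbenzenesulfonate, via epoxy alcohol 5 (not isolated)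
Conditions: Ti(OiPr)4 (5 mol%), L-(+)-DIPT (6 mol%), t-BuOOH, 4 Å MS, CH2Cl2, −20 °C; then TsCl, Et3N, DMAP (cat.), −10 °C
Reagents that add atoms: tert-butyl hydroperoxide (CC(C)(C)OO); 4-methylbenzenesulfonyl chloride (Cc1ccc(cc1)S(=O)(=O)Cl)
Why: Sharpless asymmetric epoxidation: the Ti–L-(+)-tartrate catalyst delivers the peroxide oxygen to one face of the allylic alcohol and so sets the (2S) epoxide (about 90–94% ee, raised by recrystallising 6), and in-situ tosylation captures the volatile, water-soluble epoxy alcohol 5 without touching the stereocenter.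

**Step 3**
Reactants: 6 [(2S)-3,3-dimethyloxiran-2-yl]methyl 4-methylbenzenesulfonate; 7 2,4-dihydroxybenzoic acid
Product: 10 methyl 2-{[(2R)-1,3-dihydroxy-3-methylbutan-2-yl]oxy}-4-hydroxybenzoate, via epoxy ester 8 (not isolated), via lactone 9 (not isolated)
Conditions: KHCO3, DMF, 50 °C; then Cs2CO3 (0.3 equiv), DMF (0.01 M), 85 °C; then MeOH, rt
Reagents that add atoms: methanol (CO)
Why: Carboxylate SN2 at the primary tosylate gives 8 with the epoxide intact, the ortho-phenoxide then opens the tethered epoxide by intramolecular SN2 (7-exo-tet) at the secondary carbon, the only one open to backside attack, so that (S) is inverted to the (R) aryl ether center of 9, and base-catalysed transesterification with methanol opens the twisted aryl lactone to 10.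

**Step 4**
Reactants: 10 methyl 2-{[(2R)-1,3-dihydroxy-3-methylbutan-2-yl]oxy}-4-hydroxybenzoate
Product: 11 methyl 4-hydroxy-2-{[(2S)-3-hydroxy-1-iodo-3-methylbutan-2-yl]oxy}benzoate
Conditions: PPh3, I2, imidazole, CH2Cl2, 0 °C → rt
Reagents that add atoms: iodine (II)
Why: Appel-type iodination (Garegg–Samuelsson conditions) converts only the primary alcohol into the iodide by SN2 at CH2, the phenol and the tertiary alcohol stay free and the adjacent stereocenter is untouched (its descriptor becomes S only because CH2I now outranks the carbinol carbon).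

**Step 5**
Reactants: 3 1-[2,4,6-trihydroxy-3,5-bis(3-methylbut-2-en-1-yl)phenyl]ethan-1-one; 11 methyl 4-hydroxy-2-{[(2S)-3-hydroxy-1-iodo-3-methylbutan-2-yl]oxy}benzoate
Product: 14 target CNP0328977.2, the (R)-5,7,4′-trihydroxy-6,8-diprenylflavone whose C-3 and 2′-oxygen are bridged by CH2–CH[C(CH3)2OH] (oxepine ring), via acyclic iodo diketone 12 (not isolated), via cyclic diketone 13 (not isolated)
Conditions: LiHMDS (7.5 equiv), THF–DMPU, −78 → 45 °C; then 1 M HCl/MeOH, 40 °C
Reagents that add atoms: none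
Why: Proposed new method: the lithium polyanion of 3 is C-acylated by the methyl ester of 11 (Claisen condensation) to diketonate 12, which closes the oxepine by 7-exo-tet C-alkylation at the primary iodide to 13 (if alkylation comes first, a Dieckmann closure leads to the same 13), and acid then cyclodehydrates the 2-hydroxyaryl 1,3-diketone to the pyranone, the stereocenter having no acidic hydrogen and taking no part in any bond change; the closest known reaction types are the one-pot polyanion Claisen–cyclodehydration (Baker–Venkataraman-type) flavone synthesis and the alkylative/Dieckmann annulation of ketone enolates with ω-halo esters.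

**Compound list**
1 | 2,4,6-trihydroxyacetophenone | CC(=O)c1c(O)cc(O)cc1O | starting material
2 | prenyl bromide (1-bromo-3-methylbut-2-ene) | CC(C)=CCBr | starting material
3 | 1-[2,4,6-trihydroxy-3,5-bis(3-methylbut-2-en-1-yl)phenyl]ethan-1-one | CC(=O)c1c(O)c(CC=C(C)C)c(O)c(CC=C(C)C)c1O | intermediate
4 | prenol (3-methylbut-2-en-1-ol) | CC(C)=CCO | starting material
5 | [(2S)-3,3-dimethyloxiran-2-yl]methanol | OC[C@@H]1OC1(C)C | intermediate
6 | [(2S)-3,3-dimethyloxiran-2-yl]methyl 4-methylbenzenesulfonate | Cc1ccc(cc1)S(=O)(=O)OC[C@@H]1OC1(C)C | intermediate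
7 | 2,4-dihydroxybenzoic acid | O=C(O)c1ccc(O)cc1O | starting material
8 | [(2S)-3,3-dimethyloxiran-2-yl]methyl 2,4-dihydroxybenzoate | O=C(OC[C@@H]1OC1(C)C)c1ccc(O)cc1O | intermediate
9 | (2R)-8-hydroxy-2-(2-hydroxypropan-2-yl)-2,3-dihydro-5H-1,4-benzodioxepin-5-one | O=C1OC[C@H](C(C)(C)O)Oc2cc(O)ccc12 | intermediate
10 | methyl 2-{[(2R)-1,3-dihydroxy-3-methylbutan-2-yl]oxy}-4-hydroxybenzoate | COC(=O)c1ccc(O)cc1O[C@H](CO)C(C)(C)O | intermediate
11 | methyl 4-hydroxy-2-{[(2S)-3-hydroxy-1-iodo-3-methylbutan-2-yl]oxy}benzoate | COC(=O)c1ccc(O)cc1O[C@H](CI)C(C)(C)O | intermediate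
12 | 1-{4-hydroxy-2-[(2S)-3-hydroxy-1-iodo-3-methylbutan-2-yl]oxyphenyl}-3-[2,4,6-trihydroxy-3,5-bis(3-methylbut-2-en-1-yl)phenyl]propane-1,3-dione | CC(C)=CCc1c(O)c(CC=C(C)C)c(O)c(C(=O)CC(=O)c2ccc(O)cc2O[C@H](CI)C(C)(C)O)c1O | intermediate
13 | (2R)-8-hydroxy-2-(2-hydroxypropan-2-yl)-4-[2,4,6-trihydroxy-3,5-bis(3-methylbut-2-en-1-yl)benzoyl]-3,4-dihydro-1-benzoxepin-5(2H)-one (C-4 epimers) | CC(C)=CCc1c(O)c(CC=C(C)C)c(O)c(C(=O)C2C[C@H](C(C)(C)O)Oc3cc(O)ccc3C2=O)c1O | intermediate
14 | CNP0328977.2: (R)-5,7,4′-trihydroxy-6,8-diprenylflavone with C-3 and the 2′-oxygen bridged by CH2–CH[C(CH3)2OH] (oxepine) | CC(C)=CCc1c(O)c(CC=C(C)C)c2oc3c(c(=O)c2c1O)C[C@H](C(C)(C)O)Oc1cc(O)ccc1-3 | target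

**Step count and risks**
Total step count: 5. Longest linear sequence: 4 steps (4 → 6 → 10 → 11 → 14); the A-ring branch 1 → 3 joins in step 5.

The three steps most likely to fail:

Step 5. The ester of 11 is deactivated by its para-phenoxide, the γ-iodo tertiary alkoxide can close to an oxetane or eliminate under amide base, and the diketonate may alkylate on oxygen. The fallback sets out from 11 and 3 and comes back at 14, and it gives up the protecting-group-free one-pot. Both hydroxyls of 11 are silylated (TESOTf, 2,6-lutidine) to methyl 2-{[(2S)-1-iodo-3-methyl-3-(triethylsilyloxy)butan-2-yl]oxy}-4-(triethylsilyloxy)benzoate F1. F1 is condensed with the polyanion of 3 (LiHMDS, THF, −78 °C → rt) and the open-chain bis-silyl diketone F2 is isolated. The oxepine is then closed in a separate soft-enolate C-alkylation (K2CO3, NaI, acetone, 50 °C) to the bis-silyl cyclic diketone F3. HCl/MeOH cyclodehydrates F3 and removes both silyl groups to give 14.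

Step 3. The ester tether must adopt its less stable E conformation for the 7-exo opening, so intermolecular attack by the more nucleophilic 4-phenoxide or ester cleavage may win. The fallback sets out from 6 (and uses 2) and comes back at 14; it replaces the ester tether by a ketone tether. The trilithio derivative of 2,4-dihydroxyacetophenone (LiHMDS, THF) is C-alkylated by 6 to 1-(2,4-dihydroxyphenyl)-3-[(2S)-3,3-dimethyloxiran-2-yl]propan-1-one F4. Cs2CO3/DMF closes the oxepine by 7-exo opening with inversion to (2R)-8-hydroxy-2-(2-hydroxypropan-2-yl)-3,4-dihydro-1-benzoxepin-5(2H)-one F5. NaH/dimethyl carbonate gives the β-keto ester F6. A thermal Mentzer-type condensation of F6 with 2,4-diprenylphloroglucinol F7 (from phloroglucinol and 2, aq KOH) in N,N-diethylaniline at 180–200 °C builds the pyranone and gives 14.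

Step 1. Double C-prenylation is low-yielding (mono-, O- and gem-dialkylated products). The fallback sets out from 1 and comes back at 3: cationic Friedel–Crafts prenylation with 2-methylbut-3-en-2-ol and BF3·OEt2 in dioxane (no halide, no base) gives 3 directly and makes no compound outside the list (F0).

**Further compounds**
F1 | step 5 | methyl 2-{[(2S)-1-iodo-3-methyl-3-(triethylsilyloxy)butan-2-yl]oxy}-4-(triethylsilyloxy)benzoate | COC(=O)c1ccc(O[Si](CC)(CC)CC)cc1O[C@H](CI)C(C)(C)O[Si](CC)(CC)CC
F2 | step 5 | 1-{2-[(2S)-1-iodo-3-methyl-3-(triethylsilyloxy)butan-2-yl]oxy-4-(triethylsilyloxy)phenyl}-3-[2,4,6-trihydroxy-3,5-bis(3-methylbut-2-en-1-yl)phenyl]propane-1,3-dione | CC(C)=CCc1c(O)c(CC=C(C)C)c(O)c(C(=O)CC(=O)c2ccc(O[Si](CC)(CC)CC)cc2O[C@H](CI)C(C)(C)O[Si](CC)(CC)CC)c1O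
F3 | step 5 | (2R)-4-[2,4,6-trihydroxy-3,5-bis(3-methylbut-2-en-1-yl)benzoyl]-8-(triethylsilyloxy)-2-[2-(triethylsilyloxy)propan-2-yl]-3,4-dihydro-1-benzoxepin-5(2H)-one | CC(C)=CCc1c(O)c(CC=C(C)C)c(O)c(C(=O)C2C[C@H](C(C)(C)O[Si](CC)(CC)CC)Oc3cc(O[Si](CC)(CC)CC)ccc3C2=O)c1O
F4 | step 3 | 1-(2,4-dihydroxyphenyl)-3-[(2S)-3,3-dimethyloxiran-2-yl]propan-1-one | O=C(CC[C@@H]1OC1(C)C)c1ccc(O)cc1O
F5 | step 3 | (2R)-8-hydroxy-2-(2-hydroxypropan-2-yl)-3,4-dihydro-1-benzoxepin-5(2H)-one | O=C1CC[C@H](C(C)(C)O)Oc2cc(O)ccc12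
F6 | step 3 | methyl (2R)-8-hydroxy-2-(2-hydroxypropan-2-yl)-5-oxo-2,3,4,5-tetrahydro-1-benzoxepine-4-carboxylate | COC(=O)C1C[C@H](C(C)(C)O)Oc2cc(O)ccc2C1=O
F7 | step 3 | 2,4-bis(3-methylbut-2-en-1-yl)benzene-1,3,5-triol | CC(C)=CCc1c(O)cc(O)c(CC=C(C)C)c1O
F0 | step 1 | none | none
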